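Readings and results were computed for an exercise, and the scatter is random.

Thursday's run at 20 °C climbs and then goes flat near 17.6%. Sunday's run, which is the flask I am asked about, does the same near 23.8%.

| setting | Sunday's | Thursday's | flask |
|---|---|---|---|
| substrate | 2 M | 2 M | 2.0 M |
| coupling partner | 0.70 equiv | 0.70 equiv | 0.700 equiv |
| initiator | 5 mol% | 5 mol% | 5 mol% |
| temperature | 25 °C | 20 °C | 25 °C |
| remark | the very flask that is asked about, followed so far | run made earlier |  |
| time |  |  | 3.0 d |

| run | time / d | target / % |
|---|---|---|
| Sunday's | 0.125 | 13.3 |
| Sunday's | 0.333 | 21.6 |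
| Sunday's | 0.625 | 23.3 |
| Sunday's | 1.04 | 24.3 |
| Sunday's | 1.67 | 22.8 |
| Sunday's | 2.08 | 23.8 |
| Sunday's | 2.50 | 24.7 |
| Thursday's | 0.125 | 8.9 |
| Thursday's | 0.333 | 12.6 |
| Thursday's | 0.625 | 18.3 |
| Thursday's | 1.04 | 16.8 |
| Thursday's | 1.67 | 17.6 |
| Thursday's | 2.08 | 17.3 |
| Thursday's | 2.50 | 17.8 |

(each reading ± 1 percentage point)

- alder: change nothing and wait 3.0 d more
- cedar: at 3.0 d take out 90% of the by-product then present, then wait 3.0 d
- maple: at 3.0 d raise the temperature by 10 K, then wait 3.0 d

- target, in percent of the substrate first charged, at 3.0 d
- what to do for the largest gain in target; "none" if nothing gains more than 2 percentage points (alder / cedar / maple / none)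
- target present, in percent of the substrate first charged, after alder
- target present, in percent of the substrate first charged, after cedar

- what is added takes up no volume worth counting

I read Sunday's flask by its rate. Up to the first reading the target grows at 1.06 d⁻¹ as a share of the substrate charged, and between the first two readings at 0.399 d⁻¹. So the rate drops by a factor 2.66 over the 0.167 d between the middles of those intervals. In the next interval it is 0.0582 d⁻¹, down by a further factor 6.86, though that gain is close to the scatter of 1 percentage point.

I take the fall as exponential and call the time in which the rate falls by a factor e the slowing time: 0.170 d, a reading with that scatter in it. Integrated in closed form, the target still to come after any moment is the rate then times the slowing time, and I call this the tail. From zero the tail is 26.1%, which stands above the plateau, so the early readings roughly foretell the late ones.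

By 3.0 d the flask has lived 17.6 slowing times, so my reckoned tail is 5.5 × 10⁻⁷ points, less than the margin of 2 points. I commit to 23.8% now and to no gain from alder. But the tail speaks of waiting, not warming, and Sunday's plateau stands above Thursday's, so I leave maple open.

The forecast gives 24% now, 24% after alder, 24% after cedar and none as best, holding that “waiting, removing by-product or warming should change nothing”. There it parts from me on maple.

The flask gives 23.8%, then 23.8% after alder and 23.8% after cedar, but the best choice is maple, worth 12 points.

    target ⇌ isomer of the product (K = 0.900, k = 0.340 h⁻¹, Ea = 86.0 kJ mol⁻¹, ΔH = −90.0 kJ mol⁻¹)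
    substrate + initiating radical → capped initiator + first chain carrier (k = 40000 M⁻¹ s⁻¹, Ea = 10.0 kJ mol⁻¹)
    substrate + second chain carrier → by-product + first chain carrier (k = 1.10 × 10⁶ M⁻¹ h⁻¹, Ea = 45.0 kJ mol⁻¹)
    2 second chain carrier → ended chains (k = 1.70 × 10⁸ M⁻¹ s⁻¹, Ea = 11.0 kJ mol⁻¹)
    coupling partner + first chain carrier → target + second chain carrier (k = 2.20 × 10⁶ M⁻¹ h⁻¹, Ea = 38.0 kJ mol⁻¹)
    coupling partner + target → over-reaction product (k = 0.170 M⁻¹ h⁻¹, Ea = 74.0 kJ mol⁻¹)
    initiator → 2 initiating radical (k = 0.0350 h⁻¹, Ea = 96.0 kJ mol⁻¹)
    (constants at 25 °C)

The neighbouring flask is this flask with 1.20 equiv of coupling partner, the other charges held. If I keep the start rate and 0.170 d unchanged, the same reckoning gives 26.1% at 3.00 d. That neighbouring flask holds 22.9% of target, with coupling partner, the limiting reagent, at 0% and over-reaction product at 38.2%.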